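**Remarks on the chemistry.** Ring numbering used throughout: O1, C2 (carries ring C), C3 (carries methyl), O4, C4a, C5 (OMe), C7 (propenyl), C8a. The configurations were re-derived from the SMILES strings: the threo (1R,2R) open-chain alcohol maps onto the trans (2R,3R) ring with retention at both centres, and no structural correction is needed. One design change is made: the ring C phenol is carried as its triisopropylsilyl ether instead of a tert-butyldimethylsilyl ether. An aryl silyl ether is a silyl donor towards the caesium alkoxide formed in the ring closure, and the bulkier group suppresses that transfer while still leaving with fluoride. The skeletons and the bond formed in the key step are unchanged.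

## Structural features

The target is a 2,3-dihydro-1,4-benzodioxine: benzene ring A is fused through C4a and C8a to the dioxane ring B, and ring C, a 4-hydroxy-3,5-dimethoxyphenyl group, is attached to C2 by a C–C bond. Ring A carries OMe at C5, next to the O4-bearing C4a, and an (E)-prop-1-enyl group at C7, para to C4a and meta to C8a. The two stereocentres are neighbours in ring B: C2 (benzylic, bonded to O1 and ring C) and C3 (bonded to O4 and methyl) are both R, which places aryl and methyl trans. The fragile groups are the styrene-type propenyl unit (acid, electrophiles, hydrogenation), the electron-rich free phenol of ring C, and the doubly activated benzylic C2–O1 ether; as a phenoxide para to C2, ring C can expel O1 through a quinone methide and so epimerise C2. The real difficulty is that ring A is unsymmetrical, so the synthesis must decide which oxygen binds which carbon (O4, beside the OMe, to C3; O1 to C2) and must fix absolute and relative configuration without passing through a benzylic cation at C2. The key step exploits that ring A, with O4, the C5 methoxy group and a three-carbon chain at C7 para to O4, is the eugenol pattern, and its only free ortho position is C8a. A bromide there allows O1–C8a to be made last, at an sp2 carbon, so that both sp3 stereocentres are only carried.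

## Logic of the disconnections

**12 to 11.** Only the O–Si bond on the ring C phenol is involved. The phenol is masked because it would quench the organometallic reagent and interfere with the palladium chemistry earlier on. The demand on the forward step is a fluoride cleavage that does not leave a free phenoxide standing, since that could open the C2–O1 bond.

**11 to 10.** No skeletal bond is cut; the side-chain double bond at C7 is moved out of conjugation to the terminal position. The allyl group tolerates the bromination, organometallic and cross-coupling conditions better than a styrene, and it makes ring A identical with that of 1. The forward isomerisation must stop at the conjugated position and give the E isomer.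

**10 to 9.** The O1–C8a bond is cut, which opens ring B. This bond lies at an sp2 carbon and touches neither stereocentre, so the ring problem becomes an acyclic threo aryloxy alcohol whose two centres can be set by open-chain control. The forward step must let C–O reductive elimination outrun β-hydride elimination of a secondary benzylic alkoxide on an electron-rich aryl palladium species, and all protecting groups must survive carbonate in hot toluene.

**9 to 5 and 8.** The C2–C(ring C) bond is cut at the benzylic carbinol. This splits the molecule into two halves of similar size and creates C2 in the bond-forming step. The forward addition must be directed by the C3 ether oxygen (chelate control) to give the threo isomer, and the aryl nucleophile must not exchange with the aryl bromide of 5.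

**8 to 7 to 6.** The C–Mg bond is traced back to the C–Br bond and the silyl ether to the free phenol. These are functional-group changes on a commercial arene. The silyl group must survive magnesium insertion and, later, carbonate.

**5 to 4 to 2 and 3.** The aldehyde is taken back to the ester oxidation level, then the O4–C3 bond is cut. Substitution at the carbinol carbon of 3 with inversion brings C3 from the chiral pool in the required R configuration. The forward steps must give clean inversion with a di-ortho-substituted phenol and must avoid enolisation of the α-aryloxy carbonyl compounds.

**2 to 1.** The C8a–Br bond is cut. Compound 1 already holds every carbon and oxygen of ring A in the correct positions. The forward bromination must take the single free ortho position of the phenol without touching the allyl double bond.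

## Other disconnections considered

**Alternative 1:** The cut removes O4–C3 and C3–C2 together and leaves O1–C8a for a later ring closure. In the forward step Rh2(OAc)4 would decompose ethyl diazoacetate A3 in the presence of phenol 2, the aldehyde 3,5-dimethoxy-4-(tert-butyldimethylsilyloxy)benzaldehyde A2 and a chiral phosphoric acid. The phenol oxygen would add to the rhodium carbene, and the oxonium ylide would have to be intercepted by the acid-activated aldehyde before its 1,2-proton shift, giving the bromo hydroxy ester A1.
- In its favour: two skeletal bonds and both stereocentres would arise in one catalytic operation from achiral components, with no chiral-pool reagent and no configurationally labile aldehyde. On convergence, and on creating rather than carrying stereocentres, it is the better design.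
- Against it: C3 arrives with an ethoxycarbonyl group where the target has methyl. Taking it down (reduction, selective sulfonylation of the primary alcohol, hydride displacement) costs about three operations next to an aryl bromide and a free benzylic alcohol.
- Mechanistic doubts: ylides from phenols collapse very quickly to plain O–H insertion products; A2 is an electron-rich, weakly electrophilic aldehyde; the acceptor-only carbene from A3 could also cyclopropanate the allyl group of 2; and both relative and absolute control would rest on one ion-pairing catalyst.
- Comparison: A1 has the same bromide–alcohol relationship as 9, so the same palladium closure would follow, and the two plans are equal from that point on. Overall the alternative should come to nine or ten steps against eight, and its central step is far less predictable than an invertive substitution followed by a chelate-controlled addition.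

**Alternative 2:** The cut removes both ring B oxygen–carbon bonds made after the stereocentres: O1–C2 and O4–C4a. The roles of the ring A oxygens are reversed, so the phenol oxygen becomes O1. In the forward step the phenoxide of methyl 4-bromo-3-hydroxy-5-methoxybenzoate A6 would open the cis-epoxide (2S,3R)-2-[4-(benzyloxy)-3,5-dimethoxyphenyl]-3-methyloxirane A5 at its benzylic carbon with inversion. The freed C3 alkoxide would then be arylated at C4a under CuI catalysis in the same pot, giving the benzodioxane ester A4.
- In its favour: ring B would be finished in one operation, which is better than the three separate bond-forming steps of the chosen plan. Both stereocentres would come from one catalytic asymmetric epoxidation. The alkoxide that is arylated is not benzylic and the metal is copper, so β-hydride elimination is of little concern; on this point it is the better plan. On stereochemical logic the two plans are equal, since anti opening of a cis-epoxide and a retentive arylation also lead to the trans ring.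
- Against it: A5 is an electron-rich aryl epoxide that ionises readily at the benzylic carbon, which would leak configuration at C2 and invite rearrangement to a ketone under warm, Lewis acidic copper conditions. Its preparation needs a Z-selective olefination and an enantioselective epoxidation of a substrate class prone to trans-epoxide leakage.
- Further costs: opening at the wrong epoxide carbon would exchange the positions of aryl and methyl relative to the ring A oxygens. A6 is not a bulk chemical. The ester of A4 has to be converted to the propenyl group by reduction and an E-selective ethylidenation, and the benzyl ether cannot be removed by hydrogenolysis once the alkene is present.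
- Comparison: about ten steps are expected against eight, and the eugenol side chain cannot be used.

**Alternative 3:** The cut is O1–C2, with C2 becoming a stereocentre in the ring closure. In the forward step a controlled-potential anodic two-electron oxidation of the bisphenol 3-hydroxy-4-{[(2R)-1-(4-hydroxy-3,5-dimethoxyphenyl)propan-2-yl]oxy}-5-methoxybenzaldehyde A8 would turn its 4-alkyl-2,6-dimethoxyphenol part into a para-quinone methide. The ring A hydroxyl would add to it at C2 in a 6-exo closure to give the benzodioxane aldehyde A7.
- In its favour: no transition metal and no protecting group would be needed at the ring-closing stage, and the oxidant is electricity. A7 already has the free ring C phenol. The step count could be equal to or one lower than that of the chosen plan; on reagent economy and on creating a stereocentre it is the better plan.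
- Against it: C2 would be set only by 1,2-induction from the C3 methyl group in an addition to a planar quinone methide. The trans isomer is favoured (aryl and methyl both equatorial) but is not guaranteed by a stereospecific event, whereas the chosen plan fixes C2 in an open-chain chelate and then only carries it.
- Further costs: A7 is itself a 4-alkyl-2,6-dimethoxyphenol with an even more activated benzylic hydrogen, so over-oxidation is a built-in competitor. The propenyl group cannot be present at the anode, which is why C7 is an aldehyde, and the final E-selective olefination must then be run on a free phenol. A8 would also have to be made by an invertive etherification at a secondary homobenzylic carbon, where elimination to a styrene competes.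

Key step: step 6

## Route

Step 1
Reactants: 1 eugenol (4-allyl-2-methoxyphenol)
Product: 2 4-allyl-2-bromo-6-methoxyphenol
Conditions: NBS (1.0 equiv), iPr2NH (10 mol%), CH2Cl2, 0 °C
Reagents that add atoms: N-bromosuccinimide, O=C1CCC(=O)N1Br
Why: Amine-mediated ortho-bromination of a phenol (electrophilic aromatic substitution); the para position is blocked by the allyl group and only one ortho position is free, and delivery of bromine through the hydrogen-bonded N-bromoamine should be faster than bromonium formation at the unactivated terminal alkene.

Step 2
Reactants: 2 4-allyl-2-bromo-6-methoxyphenol; 3 ethyl (S)-lactate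
Product: 4 ethyl (R)-2-(4-allyl-2-bromo-6-methoxyphenoxy)propanoate
Conditions: PPh3, DIAD, THF, 0 °C to rt
Reagents that add atoms: none
Why: Mitsunobu etherification; the acidic ortho-bromophenol displaces the alkoxyphosphonium group of the lactate by SN2, so the S carbinol carbon is inverted to the R configuration that becomes C3.

Step 3
Reactants: 4 ethyl (R)-2-(4-allyl-2-bromo-6-methoxyphenoxy)propanoate
Product: 5 (R)-2-(4-allyl-2-bromo-6-methoxyphenoxy)propanal
Conditions: iBu2AlH (1.05 equiv), CH2Cl2, −78 °C; MeOH, then aq. KNaC4H4O6 (potassium sodium tartrate)
Reagents that add atoms: none
Why: Partial reduction of an ester to the aldehyde; the tetrahedral aluminium alkoxide, held by the α-oxygen, persists at −78 °C and releases the aldehyde only on work-up, the stereocentre is not touched, and the crude aldehyde is used at once to limit enolisation.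

Step 4
Reactants: 6 4-bromo-2,6-dimethoxyphenol
Product: 7 (4-bromo-2,6-dimethoxyphenoxy)triisopropylsilane
Conditions: iPr3SiCl, imidazole, DMF, rt
Reagents that add atoms: triisopropylsilyl chloride, CC(C)[Si](Cl)(C(C)C)C(C)C
Why: O-silylation of a phenol through the silylimidazolium species; the bulky group is chosen to resist the Grignard reagent and, later, carbonate and alkoxide.

Step 5
Reactants: 7 (4-bromo-2,6-dimethoxyphenoxy)triisopropylsilane; 5 (R)-2-(4-allyl-2-bromo-6-methoxyphenoxy)propanal
Product: 9 (1R,2R)-2-(4-allyl-2-bromo-6-methoxyphenoxy)-1-[3,5-dimethoxy-4-(triisopropylsilyloxy)phenyl]propan-1-ol, via arylmagnesium bromide 8 (not isolated)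
Conditions: 7, Mg turnings, I2 (cat.), THF, reflux; then added to 5, MgBr2·OEt2, CH2Cl2, −78 °C; aq. NH4Cl
Reagents that add atoms: none
Why: Grignard addition under Cram chelate control: magnesium bridges the carbonyl oxygen and the C2 ether oxygen, which stays Lewis basic because the two ortho substituents twist it out of conjugation with ring A, and the aryl group enters from the face of the small hydrogen, anti to methyl, which sets C1 as R (threo). Aryl–bromine exchange with the bromide of 5 is not expected at −78 °C.

Step 6
Reactants: 9 (1R,2R)-2-(4-allyl-2-bromo-6-methoxyphenoxy)-1-[3,5-dimethoxy-4-(triisopropylsilyloxy)phenyl]propan-1-ol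
Product: 10 (2R,3R)-2-[3,5-dimethoxy-4-(triisopropylsilyloxy)phenyl]-5-methoxy-3-methyl-7-(prop-2-en-1-yl)-2,3-dihydro-1,4-benzodioxine
Conditions: Pd(OAc)2 (3 mol%), rac-2-(di-tert-butylphosphino)-1,1'-binaphthyl (4 mol%), Cs2CO3 (1.5 equiv), toluene, 70 °C
Reagents that add atoms: none
Why: Pd(OAc)2 is reduced in the flask to zerovalent palladium, which inserts into the C8a–Br bond, and Cs2CO3 deprotonates the coordinated benzylic hydroxyl so that the alkoxide replaces bromide on divalent palladium. C–O reductive elimination from the resulting seven-membered aryl palladium alkoxide forms O1–C8a and returns zerovalent palladium. The closest known reaction type is the Buchwald–Hartwig-type intramolecular etherification of secondary alcohols with aryl bromides to chromans and 1,4-benzodioxanes. Ring B closes in a 6-exo mode onto the sp2 carbon C8a, through a palladacycle one atom larger than the ring formed. No stereocentre is created: C2 and C3 keep all their bonds, so the threo (1R,2R) alcohol gives the trans (2R,3R) ring with aryl and methyl both equatorial. The step needs reductive elimination to beat β-hydride elimination of the C2 hydrogen, which would give the aryl ketone and a debrominated arene; the bulky, electron-rich di-tert-butyl biaryl phosphine crowds palladium and speeds reductive elimination, and the fixed ortho relationship of O4 and bromine on ring A makes the closure intramolecular and six-membered. It also needs alkoxide capture to be faster than Heck-type insertion of the terminal alkene, which the intramolecular setting favours, and any migration of the allyl double bond would only anticipate step 7. The triisopropylsilyl ether is expected to withstand carbonate and alkoxide under these conditions.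

Step 7
Reactants: 10 (2R,3R)-2-[3,5-dimethoxy-4-(triisopropylsilyloxy)phenyl]-5-methoxy-3-methyl-7-(prop-2-en-1-yl)-2,3-dihydro-1,4-benzodioxine
Product: 11 (2R,3R)-2-[3,5-dimethoxy-4-(triisopropylsilyloxy)phenyl]-5-methoxy-3-methyl-7-[(E)-prop-1-en-1-yl]-2,3-dihydro-1,4-benzodioxine
Conditions: PdCl2(MeCN)2 (5 mol%), CH2Cl2, rt to 40 °C
Reagents that add atoms: none
Why: Palladium-catalysed olefin isomerisation of an allylarene by reversible hydride addition and elimination; conjugation with ring A drives the migration and the thermodynamically favoured E isomer should predominate, while neither stereocentre nor the silyl ether is involved.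

Step 8
Reactants: 11 (2R,3R)-2-[3,5-dimethoxy-4-(triisopropylsilyloxy)phenyl]-5-methoxy-3-methyl-7-[(E)-prop-1-en-1-yl]-2,3-dihydro-1,4-benzodioxine
Product: 12 4-[(2R,3R)-5-methoxy-3-methyl-7-[(E)-prop-1-en-1-yl]-2,3-dihydro-1,4-benzodioxin-2-yl]-2,6-dimethoxyphenol (target)
Conditions: Bu4NF (1.1 equiv), AcOH (1.1 equiv), THF, 0 °C
Reagents that add atoms: none
Why: Fluoride cleavage of an aryl silyl ether; the acetic acid buffer protonates the phenoxide as it forms, so that opening of the C2–O1 bond through a quinone methide, and with it epimerisation at C2, is not expected.

## Compound list

1 | eugenol (4-allyl-2-methoxyphenol) | C=CCc1ccc(O)c(OC)c1 | starting material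
2 | 4-allyl-2-bromo-6-methoxyphenol | C=CCc1cc(Br)c(O)c(OC)c1 | intermediate
3 | ethyl (S)-lactate | C[C@H](O)C(=O)OCC | starting material
4 | ethyl (R)-2-(4-allyl-2-bromo-6-methoxyphenoxy)propanoate | C=CCc1cc(Br)c(O[C@H](C)C(=O)OCC)c(OC)c1 | intermediate
5 | (R)-2-(4-allyl-2-bromo-6-methoxyphenoxy)propanal | C=CCc1cc(Br)c(O[C@H](C)C=O)c(OC)c1 | intermediate
6 | 4-bromo-2,6-dimethoxyphenol | COc1cc(Br)cc(OC)c1O | starting material
7 | (4-bromo-2,6-dimethoxyphenoxy)triisopropylsilane | COc1cc(Br)cc(OC)c1O[Si](C(C)C)(C(C)C)C(C)C | intermediate
8 | [3,5-dimethoxy-4-(triisopropylsilyloxy)phenyl]magnesium bromide | COc1cc([Mg]Br)cc(OC)c1O[Si](C(C)C)(C(C)C)C(C)C | intermediate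
9 | (1R,2R)-2-(4-allyl-2-bromo-6-methoxyphenoxy)-1-[3,5-dimethoxy-4-(triisopropylsilyloxy)phenyl]propan-1-ol | C=CCc1cc(Br)c(O[C@H](C)[C@H](O)c2cc(OC)c(O[Si](C(C)C)(C(C)C)C(C)C)c(OC)c2)c(OC)c1 | intermediate
10 | (2R,3R)-2-[3,5-dimethoxy-4-(triisopropylsilyloxy)phenyl]-5-methoxy-3-methyl-7-(prop-2-en-1-yl)-2,3-dihydro-1,4-benzodioxine | C=CCc1cc(OC)c2c(c1)O[C@H](c1cc(OC)c(O[Si](C(C)C)(C(C)C)C(C)C)c(OC)c1)[C@@H](C)O2 | intermediate
11 | (2R,3R)-2-[3,5-dimethoxy-4-(triisopropylsilyloxy)phenyl]-5-methoxy-3-methyl-7-[(E)-prop-1-en-1-yl]-2,3-dihydro-1,4-benzodioxine | C/C=C/c1cc(OC)c2c(c1)O[C@H](c1cc(OC)c(O[Si](C(C)C)(C(C)C)C(C)C)c(OC)c1)[C@@H](C)O2 | intermediate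
12 | 4-[(2R,3R)-5-methoxy-3-methyl-7-[(E)-prop-1-en-1-yl]-2,3-dihydro-1,4-benzodioxin-2-yl]-2,6-dimethoxyphenol | C/C=C/c1cc(OC)c2c(c1)O[C@H](c1cc(OC)c(O)c(OC)c1)[C@@H](C)O2 | target

## Step count and least certain steps

Total: 8 steps. Longest linear sequence: 7 steps (1 to 2 to 4 to 5 to 9 to 10 to 11 to 12, steps 1, 2, 3, 5, 6, 7, 8); the ring C branch (steps 4 and 5) joins at 9.

**Step 6 (key step).** The most likely failure is β-hydride elimination from the palladium alkoxide followed by reductive loss of bromine, because the electron-rich ring A slows C–O reductive elimination. Lesser risks are consumption of the terminal alkene by Heck-type insertion and transfer of the silyl group to the alkoxide. The fallback replaces the palladium cross-coupling by an Ullmann-type etherification on a different halide. It sets out from 9, which would undergo a copper-catalysed aromatic Finkelstein exchange (CuI, NaI, trans-N,N'-dimethylcyclohexane-1,2-diamine, dioxane, 110 °C) to the aryl iodide (1R,2R)-2-(4-allyl-2-iodo-6-methoxyphenoxy)-1-[3,5-dimethoxy-4-(triisopropylsilyloxy)phenyl]propan-1-ol F1. Ring closure with CuI, 3,4,7,8-tetramethyl-1,10-phenanthroline and Cs2CO3 in toluene at 100 °C would return to the route at 10. Copper alkoxides of this kind are not prone to β-hydride elimination and do not engage the alkene, and both stereocentres are again only carried.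

**Step 5.** Facial selectivity may be poor if the aryl ether oxygen chelates magnesium weakly, so that the open Felkin–Anh pathway to the erythro isomer competes; the aldehyde may also enolise before it is consumed, eroding C3. The fallback avoids the aldehyde and sets C1 by reduction instead of by C–C bond formation. It sets out from 4, which with MeNH(OMe)·HCl and iPrMgCl in THF at −20 °C would give the Weinreb amide (R)-2-(4-allyl-2-bromo-6-methoxyphenoxy)-N-methoxy-N-methylpropanamide F2. Addition of 8 in THF at 0 °C would give the ketone (R)-2-(4-allyl-2-bromo-6-methoxyphenoxy)-1-[3,5-dimethoxy-4-(triisopropylsilyloxy)phenyl]propan-1-one F3. Reduction with LiBH(sBu)3 in THF at −78 °C, under Felkin–Anh control with the aryloxy group anti to the incoming hydride, should give the threo alcohol and return to the route at 9.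

**Step 1.** Electrophilic bromine may add to the allyl double bond, or a second ring bromination may occur, in competition with the ortho substitution. The fallback protects the alkene as its dibromide during the ring bromination. It sets out from 1, which with Br2 (2 equiv) in CH2Cl2 at 0 °C would give racemic 2-bromo-4-(2,3-dibromopropyl)-6-methoxyphenol F4. Zn dust in AcOH/EtOH would then remove the vicinal bromines, restore the alkene and return to the route at 2.

**Step 2.** The di-ortho-substituted phenol may attack the alkoxyphosphonium ion slowly, so that elimination to the acrylate, alkylation of the reduced azo reagent, or partial loss of configurational purity competes. The fallback changes the activation of the lactate from in-situ phosphonium to an isolated sulfonate. It sets out from 3, which with TsCl and pyridine would give ethyl (S)-2-(tosyloxy)propanoate F5. Displacement by the phenoxide of 2 (K2CO3, MeCN, 60 °C) with inversion would return to the route at 4.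

## Further compounds

F1 | step 6 | (1R,2R)-2-(4-allyl-2-iodo-6-methoxyphenoxy)-1-[3,5-dimethoxy-4-(triisopropylsilyloxy)phenyl]propan-1-ol | C=CCc1cc(I)c(O[C@H](C)[C@H](O)c2cc(OC)c(O[Si](C(C)C)(C(C)C)C(C)C)c(OC)c2)c(OC)c1
F2 | step 5 | (R)-2-(4-allyl-2-bromo-6-methoxyphenoxy)-N-methoxy-N-methylpropanamide | C=CCc1cc(Br)c(O[C@H](C)C(=O)N(C)OC)c(OC)c1
F3 | step 5 | (R)-2-(4-allyl-2-bromo-6-methoxyphenoxy)-1-[3,5-dimethoxy-4-(triisopropylsilyloxy)phenyl]propan-1-one | C=CCc1cc(Br)c(O[C@H](C)C(=O)c2cc(OC)c(O[Si](C(C)C)(C(C)C)C(C)C)c(OC)c2)c(OC)c1
F4 | step 1 | 2-bromo-4-(2,3-dibromopropyl)-6-methoxyphenol (racemic) | COc1cc(CC(Br)CBr)cc(Br)c1O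
F5 | step 2 | ethyl (S)-2-(tosyloxy)propanoate | C[C@H](OS(=O)(=O)c1ccc(C)cc1)C(=O)OCC
A1 | alternative 1 | ethyl (2S,3R)-2-(4-allyl-2-bromo-6-methoxyphenoxy)-3-hydroxy-3-[4-(tert-butyldimethylsilyloxy)-3,5-dimethoxyphenyl]propanoate | C=CCc1cc(Br)c(O[C@H](C(=O)OCC)[C@H](O)c2cc(OC)c(O[Si](C)(C)C(C)(C)C)c(OC)c2)c(OC)c1
A2 | alternative 1 | 3,5-dimethoxy-4-(tert-butyldimethylsilyloxy)benzaldehyde | COc1cc(C=O)cc(OC)c1O[Si](C)(C)C(C)(C)C
A3 | alternative 1 | ethyl diazoacetate | CCOC(=O)C=[N+]=[N-]
A4 | alternative 2 | methyl (2R,3R)-2-[4-(benzyloxy)-3,5-dimethoxyphenyl]-5-methoxy-3-methyl-2,3-dihydro-1,4-benzodioxine-7-carboxylate | COC(=O)c1cc(OC)c2c(c1)O[C@H](c1cc(OC)c(OCc3ccccc3)c(OC)c1)[C@@H](C)O2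
A5 | alternative 2 | (2S,3R)-2-[4-(benzyloxy)-3,5-dimethoxyphenyl]-3-methyloxirane | C[C@H]1O[C@H]1c1cc(OC)c(OCc2ccccc2)c(OC)c1
A6 | alternative 2 | methyl 4-bromo-3-hydroxy-5-methoxybenzoate | COC(=O)c1cc(O)c(Br)c(OC)c1
A7 | alternative 3 | (2R,3R)-2-(4-hydroxy-3,5-dimethoxyphenyl)-5-methoxy-3-methyl-2,3-dihydro-1,4-benzodioxine-7-carbaldehyde | O=Cc1cc(OC)c2c(c1)O[C@H](c1cc(OC)c(O)c(OC)c1)[C@@H](C)O2
A8 | alternative 3 | 3-hydroxy-4-{[(2R)-1-(4-hydroxy-3,5-dimethoxyphenyl)propan-2-yl]oxy}-5-methoxybenzaldehyde | O=Cc1cc(OC)c(O[C@H](C)Cc2cc(OC)c(O)c(OC)c2)c(O)c1
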